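**Retrosynthetic overview**
1. Isocycloheterophyllin 20 comes from its tris-silyl ether 19 by fluoride deprotection.
2. Ring C (pyranone) is closed last: 19 comes from diketone 17 by para-Claisen–Cope shift of an O-prenyl ether (puts prenyl on C6, frees O1), then cyclodehydration.
3. Ring D (oxepine) and the C3–CH2 bond: 17 comes from 2'-hydroxy-1,3-diketone 15 and propargylic carbonate 3. Palladium turns 3 into a 2-aryloxy-π-allyl cation, an O-arylated α-keto cation (enolonium) equivalent, which alkylates the diketone carbon.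
4. 15 comes from aldol addition and oxidation of ring-B acetophenone 12 with ring-A aldehyde 10.
5. 10 comes from phloroglucinaldehyde 4, with the chromene made by a chelation-directed propargyl ether Claisen. Ring order: chromene, then oxepine (ring D), then pyranone (ring C).

Assumption: the target has no stereocentre and no stereogenic double bond, so the "single enantiomer" is the achiral compound itself; the stereocentres that appear in 14, 17 and 18 are racemic and are erased in steps 8 and 10.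

**Route**

Step 1
Reactants: 1 2-methylbut-3-yn-2-ol
Product: 3 tert-butyl (2-methylbut-3-yn-2-yl) carbonate, via lithium 2-methylbut-3-yn-2-olate 2 (not isolated)
Conditions: n-BuLi (1.0 equiv), THF, −78 °C; then Boc2O, −78 °C → rt; aq NH4Cl
Reagents that add atoms: di-tert-butyl dicarbonate CC(C)(C)OC(=O)OC(=O)OC(C)(C)C; n-butyllithium [Li]CCCC (lithium of 2 only)
Why: alkoxycarbonylation of the tertiary lithium alkoxide by Boc2O; one equivalent of base removes the OH proton (pKa about 17) before the alkyne C–H.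

Step 2
Reactants: 4 2,4,6-trihydroxybenzaldehyde; 3 tert-butyl (2-methylbut-3-yn-2-yl) carbonate
Product: 5 2,6-dihydroxy-4-[(2-methylbut-3-yn-2-yl)oxy]benzaldehyde
Conditions: CuCl2·2H2O (1 mol %), DBU (1.2 equiv), MeCN/DMF, 0 °C
Reagents that add atoms: none
Why: copper-catalysed propargylic etherification through a copper allenylidene; one equivalent of DBU deprotonates only the para OH, the most acidic one, because both ortho OH groups are hydrogen-bonded to the formyl group.

Step 3
Reactants: 5 2,6-dihydroxy-4-[(2-methylbut-3-yn-2-yl)oxy]benzaldehyde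
Product: 6 2-hydroxy-4-[(2-methylbut-3-yn-2-yl)oxy]-6-(triisopropylsilyloxy)benzaldehyde
Conditions: TIPSCl (1.05 equiv), imidazole, DMF, 0 °C → rt
Reagents that add atoms: chlorotri(propan-2-yl)silane CC(C)[Si](Cl)(C(C)C)C(C)C
Why: silyl ether formation; the two OH groups are equivalent by symmetry, and after the first silylation the remaining OH is locked in the chelate with CHO, so the reaction stops at the mono-ether.

Step 4
Reactants: 6 2-hydroxy-4-[(2-methylbut-3-yn-2-yl)oxy]-6-(triisopropylsilyloxy)benzaldehyde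
Product: 8 5-hydroxy-2,2-dimethyl-7-(triisopropylsilyloxy)-2H-chromene-6-carbaldehyde, via allenylphenol 7 (not isolated)
Conditions: xylenes, 140 °C, sealed tube
Reagents that add atoms: none
Why: aryl propargyl ether Claisen rearrangement, 1,5-hydrogen shift and oxa-6π electrocyclisation; the [3,3] shift goes to the ring carbon next to the hydrogen-bonded OH (bond fixation by the chelate, and away from the bulky silyl ether), and the ring oxygen is the original ether oxygen, as in the 2,4-dihydroxybenzaldehyde series.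

Step 5
Reactants: 8 5-hydroxy-2,2-dimethyl-7-(triisopropylsilyloxy)-2H-chromene-6-carbaldehyde; 9 3-methylbut-2-en-1-ol
Product: 10 2,2-dimethyl-5-(3-methylbut-2-enyloxy)-7-(triisopropylsilyloxy)-2H-chromene-6-carbaldehyde
Conditions: PPh3, DIAD, THF, 0 °C → rt
Reagents that add atoms: none
Why: Mitsunobu etherification, a neutral way to prenylate a chelated ortho-formyl phenol without touching the aryl silyl ether; this prenyl ether later serves both as the mask for O1 and as the source of the C6 prenyl group.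

Step 6
Reactants: 11 1-(2,4,5-trihydroxyphenyl)ethan-1-one
Product: 12 1-[2-hydroxy-4,5-bis(triisopropylsilyloxy)phenyl]ethan-1-one
Conditions: TIPSCl (2.2 equiv), imidazole, DMF, rt
Reagents that add atoms: chlorotri(propan-2-yl)silane CC(C)[Si](Cl)(C(C)C)C(C)C
Why: silyl ether formation at the two free phenols; the OH ortho to the acetyl group is chelated and stays free.

Step 7
Reactants: 12 1-[2-hydroxy-4,5-bis(triisopropylsilyloxy)phenyl]ethan-1-one; 10 2,2-dimethyl-5-(3-methylbut-2-enyloxy)-7-(triisopropylsilyloxy)-2H-chromene-6-carbaldehyde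
Product: 14 3-[2,2-dimethyl-5-(3-methylbut-2-enyloxy)-7-(triisopropylsilyloxy)-2H-chromen-6-yl]-3-hydroxy-1-[2-hydroxy-4,5-bis(triisopropylsilyloxy)phenyl]propan-1-one (racemic), via dilithium dianion 13 (not isolated)
Conditions: LiN(SiMe3)2 (2.2 equiv), THF, −78 °C; then 10, −78 °C; AcOH, −78 °C
Reagents that add atoms: lithium bis(trimethylsilyl)amide [Li]N([Si](C)(C)C)[Si](C)(C)C (lithium of 13 only)
Why: aldol addition of the phenoxide–enolate dianion of an ortho-hydroxyacetophenone to an aldehyde; the cold acidic quench prevents dehydration to the chalcone, and the new stereocentre is racemic and is oxidised away in step 8.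

Step 8
Reactants: 14 the aldol adduct from step 7
Product: 15 1-[2,2-dimethyl-5-(3-methylbut-2-enyloxy)-7-(triisopropylsilyloxy)-2H-chromen-6-yl]-3-[2-hydroxy-4,5-bis(triisopropylsilyloxy)phenyl]propane-1,3-dione
Conditions: Dess–Martin periodinane (1.2 equiv), pyridine, CH2Cl2, 0 °C
Reagents that add atoms: none
Why: Dess–Martin oxidation of a β-hydroxy ketone to the 1,3-diketone; the fast, cold, pyridine-buffered oxidation spares the chelated phenol, the prenyl ether and the chromene, and no acid is present that could close the wrong chromone through the 2'-OH.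

Step 9
Reactants: 15 the 2'-hydroxy-1,3-diketone from step 8; 3 tert-butyl (2-methylbut-3-yn-2-yl) carbonate
Product: 17 4-{[2,2-dimethyl-5-(3-methylbut-2-enyloxy)-7-(triisopropylsilyloxy)-2H-chromen-6-yl]carbonyl}-2-(propan-2-ylidene)-7,8-bis(triisopropylsilyloxy)-3,4-dihydro-1-benzoxepin-5(2H)-one (racemic), via disodium salt 16 (not isolated)
Conditions: NaOt-Bu (2.05 equiv), THF, 0 °C; then 3 (1.2 equiv), Pd2(dba)3·CHCl3 (2.5 mol %), Ph2P(CH2)4PPh2 (6 mol %), degassed, 0 °C → rt; aq NH4Cl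
Reagents that add atoms: sodium tert-butoxide CC(C)(C)[O-].[Na+] (sodium of 16 only)
Why: Proposed new method: zerovalent palladium ionises 3 to an η3-propargyl palladium cation, the aryloxide of dianion 16 (its most nucleophilic site, the diketonate carbon being delocalised and hindered) adds to the central carbon, t-BuOH protonates the palladacyclobutene to a 2-aryloxy-π-allyl palladium cation, which is an O-arylated α-keto cation (enolonium) equivalent, and the tethered diketonate carbon attacks its CH2 terminus rather than the CMe2 terminus in an irreversible seven-membered Tsuji–Trost closure that fixes the exocyclic isopropylidene enol ether, while any O-allylation is reversible under palladium and the prenyl aryl ether ionises far more slowly than the propargylic carbonate; the closest known reactions are the palladium-catalysed annulations of propargylic carbonates with catechols (2-alkylidene-1,4-benzodioxanes) and with phenols that carry a tethered carbon pronucleophile (chromans).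

Step 10
Reactants: 17 the oxepine diketone from step 9
Product: 19 isocycloheterophyllin 5,4',5'-tris(triisopropylsilyl) ether, via prenylated hydroxy diketone 18 (not isolated)
Conditions: PhNEt2, 190 °C, sealed tube, argon
Reagents that add atoms: none
Why: para-Claisen–Cope rearrangement (both ortho positions of the prenyl ether are blocked, so two [3,3] shifts carry the prenyl group to the only free ring carbon, para to oxygen) unmasks the one phenol that can reach the ring-B ketone, and thermal cyclodehydration of the 2-hydroxyaryl 1,3-diketone then closes the pyranone as in the last stage of a Baker–Venkataraman flavone synthesis, erasing the stereocentre.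

Step 11
Reactants: 19 isocycloheterophyllin 5,4',5'-tris(triisopropylsilyl) ether
Product: 20 isocycloheterophyllin
Conditions: Bu4NF (3.3 equiv), AcOH (3.3 equiv), THF, 0 °C → rt, argon
Reagents that add atoms: none
Why: fluoride cleavage of three aryl silyl ethers under buffered, non-acidic conditions that spare the enol ether, the chromene, the prenyl group and the catechol.

**Compound list**

1 | 2-methylbut-3-yn-2-ol | CC(C)(O)C#C | starting material
2 | lithium 2-methylbut-3-yn-2-olate | [Li+].[O-]C(C)(C)C#C | intermediate (not isolated)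
3 | tert-butyl (2-methylbut-3-yn-2-yl) carbonate | CC(C)(C)OC(=O)OC(C)(C)C#C | intermediate
4 | 2,4,6-trihydroxybenzaldehyde | O=Cc1c(O)cc(O)cc1O | starting material
5 | 2,6-dihydroxy-4-[(2-methylbut-3-yn-2-yl)oxy]benzaldehyde | O=Cc1c(O)cc(OC(C)(C)C#C)cc1O | intermediate
6 | 2-hydroxy-4-[(2-methylbut-3-yn-2-yl)oxy]-6-(triisopropylsilyloxy)benzaldehyde | O=Cc1c(O)cc(OC(C)(C)C#C)cc1O[Si](C(C)C)(C(C)C)C(C)C | intermediate
7 | 2,4-dihydroxy-3-(3-methylbuta-1,2-dien-1-yl)-6-(triisopropylsilyloxy)benzaldehyde | O=Cc1c(O)c(C=C=C(C)C)c(O)cc1O[Si](C(C)C)(C(C)C)C(C)C | intermediate (not isolated)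
8 | 5-hydroxy-2,2-dimethyl-7-(triisopropylsilyloxy)-2H-chromene-6-carbaldehyde | O=Cc1c(O)c2C=CC(C)(C)Oc2cc1O[Si](C(C)C)(C(C)C)C(C)C | intermediate
9 | 3-methylbut-2-en-1-ol | CC(C)=CCO | starting material
10 | 2,2-dimethyl-5-(3-methylbut-2-enyloxy)-7-(triisopropylsilyloxy)-2H-chromene-6-carbaldehyde | O=Cc1c(OCC=C(C)C)c2C=CC(C)(C)Oc2cc1O[Si](C(C)C)(C(C)C)C(C)C | intermediate
11 | 1-(2,4,5-trihydroxyphenyl)ethan-1-one | CC(=O)c1cc(O)c(O)cc1O | starting material
12 | 1-[2-hydroxy-4,5-bis(triisopropylsilyloxy)phenyl]ethan-1-one | CC(=O)c1cc(O[Si](C(C)C)(C(C)C)C(C)C)c(O[Si](C(C)C)(C(C)C)C(C)C)cc1O | intermediate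
13 | dilithium phenoxide–enolate dianion of 12 | [Li+].[Li+].C=C([O-])c1cc(O[Si](C(C)C)(C(C)C)C(C)C)c(O[Si](C(C)C)(C(C)C)C(C)C)cc1[O-] | intermediate (not isolated)
14 | 3-[2,2-dimethyl-5-(3-methylbut-2-enyloxy)-7-(triisopropylsilyloxy)-2H-chromen-6-yl]-3-hydroxy-1-[2-hydroxy-4,5-bis(triisopropylsilyloxy)phenyl]propan-1-one (racemic) | OC(CC(=O)c1cc(O[Si](C(C)C)(C(C)C)C(C)C)c(O[Si](C(C)C)(C(C)C)C(C)C)cc1O)c1c(OCC=C(C)C)c2C=CC(C)(C)Oc2cc1O[Si](C(C)C)(C(C)C)C(C)C | intermediate
15 | 1-[2,2-dimethyl-5-(3-methylbut-2-enyloxy)-7-(triisopropylsilyloxy)-2H-chromen-6-yl]-3-[2-hydroxy-4,5-bis(triisopropylsilyloxy)phenyl]propane-1,3-dione | O=C(CC(=O)c1cc(O[Si](C(C)C)(C(C)C)C(C)C)c(O[Si](C(C)C)(C(C)C)C(C)C)cc1O)c1c(OCC=C(C)C)c2C=CC(C)(C)Oc2cc1O[Si](C(C)C)(C(C)C)C(C)C | intermediate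
16 | disodium phenoxide–enolate salt of 15 | [Na+].[Na+].O=C(C=C([O-])c1cc(O[Si](C(C)C)(C(C)C)C(C)C)c(O[Si](C(C)C)(C(C)C)C(C)C)cc1[O-])c1c(OCC=C(C)C)c2C=CC(C)(C)Oc2cc1O[Si](C(C)C)(C(C)C)C(C)C | intermediate (not isolated)
17 | 4-{[2,2-dimethyl-5-(3-methylbut-2-enyloxy)-7-(triisopropylsilyloxy)-2H-chromen-6-yl]carbonyl}-2-(propan-2-ylidene)-7,8-bis(triisopropylsilyloxy)-3,4-dihydro-1-benzoxepin-5(2H)-one (racemic) | CC(C)=C1CC(C(=O)c3c(OCC=C(C)C)c4C=CC(C)(C)Oc4cc3O[Si](C(C)C)(C(C)C)C(C)C)C(=O)c2cc(O[Si](C(C)C)(C(C)C)C(C)C)c(O[Si](C(C)C)(C(C)C)C(C)C)cc2O1 | intermediate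
18 | 4-{[5-hydroxy-2,2-dimethyl-8-(3-methylbut-2-enyl)-7-(triisopropylsilyloxy)-2H-chromen-6-yl]carbonyl}-2-(propan-2-ylidene)-7,8-bis(triisopropylsilyloxy)-3,4-dihydro-1-benzoxepin-5(2H)-one (racemic) | CC(C)=C1CC(C(=O)c3c(O)c4C=CC(C)(C)Oc4c(CC=C(C)C)c3O[Si](C(C)C)(C(C)C)C(C)C)C(=O)c2cc(O[Si](C(C)C)(C(C)C)C(C)C)c(O[Si](C(C)C)(C(C)C)C(C)C)cc2O1 | intermediate (not isolated)
19 | isocycloheterophyllin 5,4',5'-tris(triisopropylsilyl) ether | CC(C)=CCc1c2c(c3oc4c(c(=O)c3c1O[Si](C(C)C)(C(C)C)C(C)C)CC(=C(C)C)Oc1cc(O[Si](C(C)C)(C(C)C)C(C)C)c(O[Si](C(C)C)(C(C)C)C(C)C)cc1-4)C=CC(C)(C)O2 | intermediate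
20 | isocycloheterophyllin | CC(C)=CCc1c2c(c3oc4c(c(=O)c3c1O)CC(=C(C)C)Oc1cc(O)c(O)cc1-4)C=CC(C)(C)O2 | target

**Step count**

Total: 11 steps. Longest linear sequence: 10 steps (1 → 3 → 5 → 6 → 8 → 10 → 14 → 15 → 17 → 19 → 20); steps 1 and 6 are branch steps.

**Steps most likely to fail, with fallbacks**

Step 9 (new annulation; the diketonate carbon may attack the propargyl central carbon first and give furan-type products). The fallback sets out from 12 and comes back at 17. It builds ring D before the diketone exists, with a stoichiometric masked α-keto cation. Commercial 3-methylbuta-1,2-diene is brominated (Br2, CH2Cl2, −78 °C → rt) to 1,2-dibromo-3-methylbut-2-ene F1. The dianion of 12 (LiN(SiMe3)2, 2.2 equiv, THF, −78 °C) is C-alkylated by F1 to the bromoalkenyl ketone 4-bromo-1-[2-hydroxy-4,5-bis(triisopropylsilyloxy)phenyl]-5-methylhex-4-en-1-one F2. Copper-catalysed intramolecular O-vinylation of the phenol (CuI, copper monoiodide, 1,10-phenanthroline, Cs2CO3, toluene, 100 °C) closes the oxepinone 2-(propan-2-ylidene)-7,8-bis(triisopropylsilyloxy)-3,4-dihydro-1-benzoxepin-5(2H)-one F3. Its lithium enolate adds to aldehyde 10 to give the aldol adduct F4, and Dess–Martin oxidation of F4 gives 17.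

Step 10 (the late thermal cascade may lose isoprene or stall before cyclisation). The fallback sets out from 10 and comes back at 18, which is then dehydrated to 19. The sigmatropic step is moved to the simple aldehyde and a silyl ether replaces the prenyl ether as the mask for O1. Aldehyde 10 is heated alone (PhNEt2, 190 °C) to the para-prenylated phenol 5-hydroxy-2,2-dimethyl-8-(3-methylbut-2-enyl)-7-(triisopropylsilyloxy)-2H-chromene-6-carbaldehyde F5. TBSOTf and 2,6-lutidine give its 5-O-tert-butyldimethylsilyl ether F6. Aldol addition of dianion 13 gives hydroxy ketone F7, Dess–Martin oxidation gives diketone F8, and the palladium annulation with 3 (as in step 9) gives oxepine diketone F9. K2CO3 in MeOH at 0 °C removes only the tert-butyldimethylsilyl ether ortho to the ketone and delivers 18, which is dehydrated to 19 with PPTS in toluene at 60 °C.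

Step 4 (the Claisen shift may also go to the carbon next to the silyl ether and give the wrong chromene). The fallback sets out from 5 and comes back at 8. Regiocontrol by chelation is replaced by symmetry followed by steric differentiation: the unsilylated, symmetric ether 5 is heated (xylenes, 140 °C) and can give only one chromene, 5,7-dihydroxy-2,2-dimethyl-2H-chromene-6-carbaldehyde F10. TIPSCl and imidazole then silylate the less hindered 7-OH (flanked by H-8, whereas the 5-OH sits next to the pyran ring) to give 8; any 5-O-silyl isomer is removed by chromatography.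

**Further compounds**

F1 | step 9 | 1,2-dibromo-3-methylbut-2-ene | CC(C)=C(Br)CBr
F2 | step 9 | 4-bromo-1-[2-hydroxy-4,5-bis(triisopropylsilyloxy)phenyl]-5-methylhex-4-en-1-one | CC(C)=C(Br)CCC(=O)c1cc(O[Si](C(C)C)(C(C)C)C(C)C)c(O[Si](C(C)C)(C(C)C)C(C)C)cc1O
F3 | step 9 | 2-(propan-2-ylidene)-7,8-bis(triisopropylsilyloxy)-3,4-dihydro-1-benzoxepin-5(2H)-one | CC(C)=C1CCC(=O)c2cc(O[Si](C(C)C)(C(C)C)C(C)C)c(O[Si](C(C)C)(C(C)C)C(C)C)cc2O1
F4 | step 9 | 4-{[2,2-dimethyl-5-(3-methylbut-2-enyloxy)-7-(triisopropylsilyloxy)-2H-chromen-6-yl](hydroxy)methyl}-2-(propan-2-ylidene)-7,8-bis(triisopropylsilyloxy)-3,4-dihydro-1-benzoxepin-5(2H)-one | CC(C)=C1CC(C(O)c3c(OCC=C(C)C)c4C=CC(C)(C)Oc4cc3O[Si](C(C)C)(C(C)C)C(C)C)C(=O)c2cc(O[Si](C(C)C)(C(C)C)C(C)C)c(O[Si](C(C)C)(C(C)C)C(C)C)cc2O1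
F5 | step 10 | 5-hydroxy-2,2-dimethyl-8-(3-methylbut-2-enyl)-7-(triisopropylsilyloxy)-2H-chromene-6-carbaldehyde | O=Cc1c(O)c2C=CC(C)(C)Oc2c(CC=C(C)C)c1O[Si](C(C)C)(C(C)C)C(C)C
F6 | step 10 | 5-(tert-butyldimethylsilyloxy)-2,2-dimethyl-8-(3-methylbut-2-enyl)-7-(triisopropylsilyloxy)-2H-chromene-6-carbaldehyde | O=Cc1c(O[Si](C)(C)C(C)(C)C)c2C=CC(C)(C)Oc2c(CC=C(C)C)c1O[Si](C(C)C)(C(C)C)C(C)C
F7 | step 10 | 3-[5-(tert-butyldimethylsilyloxy)-2,2-dimethyl-8-(3-methylbut-2-enyl)-7-(triisopropylsilyloxy)-2H-chromen-6-yl]-3-hydroxy-1-[2-hydroxy-4,5-bis(triisopropylsilyloxy)phenyl]propan-1-one | OC(CC(=O)c1cc(O[Si](C(C)C)(C(C)C)C(C)C)c(O[Si](C(C)C)(C(C)C)C(C)C)cc1O)c1c(O[Si](C)(C)C(C)(C)C)c2C=CC(C)(C)Oc2c(CC=C(C)C)c1O[Si](C(C)C)(C(C)C)C(C)C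
F8 | step 10 | 1-[5-(tert-butyldimethylsilyloxy)-2,2-dimethyl-8-(3-methylbut-2-enyl)-7-(triisopropylsilyloxy)-2H-chromen-6-yl]-3-[2-hydroxy-4,5-bis(triisopropylsilyloxy)phenyl]propane-1,3-dione | O=C(CC(=O)c1cc(O[Si](C(C)C)(C(C)C)C(C)C)c(O[Si](C(C)C)(C(C)C)C(C)C)cc1O)c1c(O[Si](C)(C)C(C)(C)C)c2C=CC(C)(C)Oc2c(CC=C(C)C)c1O[Si](C(C)C)(C(C)C)C(C)C
F9 | step 10 | 4-{[5-(tert-butyldimethylsilyloxy)-2,2-dimethyl-8-(3-methylbut-2-enyl)-7-(triisopropylsilyloxy)-2H-chromen-6-yl]carbonyl}-2-(propan-2-ylidene)-7,8-bis(triisopropylsilyloxy)-3,4-dihydro-1-benzoxepin-5(2H)-one | CC(C)=C1CC(C(=O)c3c(O[Si](C)(C)C(C)(C)C)c4C=CC(C)(C)Oc4c(CC=C(C)C)c3O[Si](C(C)C)(C(C)C)C(C)C)C(=O)c2cc(O[Si](C(C)C)(C(C)C)C(C)C)c(O[Si](C(C)C)(C(C)C)C(C)C)cc2O1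
F10 | step 4 | 5,7-dihydroxy-2,2-dimethyl-2H-chromene-6-carbaldehyde | O=Cc1c(O)cc2OC(C)(C)C=Cc2c1O
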